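The route rests on the tetrasubstituted C3a=C7a alkene shared by ring A (butenolide) and ring B (cyclohexene). C7a carries the lactone carbonyl C1 and C3a the enol-ether carbon C3, so both carbons can be delivered as a transient cyclohexyne. In one operation the key step forms C7a–C1 and C3a–C3 and closes ring A as a 2-ethoxyfuran, by cycloaddition of the cyclohexyne to 5-ethoxy-4-methyloxazole and loss of acetonitrile. The furan then serves as masked butenolide and as nucleophile for butanal. The precursor is the 2-(triethylsilyl)cyclohexenyl triflate of a cis-fused cyclobutane that already bears the propyl group and the spiro-phthalide, built by dichloroketene cycloaddition to an (R)-cyclohexenyl silyl ether.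

Key step: step 13

Labels: butenolide half C1 (C=O), O2, C3, C3a, C4–C7, C7a, side chain C8–C11; phthalide half primed, C3' = spiro carbon, C8' = propyl-bearing carbon. Ring A = butenolide, ring B = six-membered carbocycle, ring C = cyclobutane (C6, C7, C3', C8'), ring D = phthalide lactone, ring E = benzene. With these labels the target is (Z,6S,7R,3'R,8'R).

Assumption: the ketene is taken to add to the allylic silyl ether with its carbonyl carbon on the alkene carbon next to the carbinol and anti to the silyloxy group; this is what makes the (R)-alcohol the correct enantiomer.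

Design note: the triflate stays on C7a and the triethylsilyl group on C3a. The precursor is reached through a regiospecific enolate and not by direct α-silylation, because the ketone precursor carries a β-acyloxy group that an equilibrating base would expel.

Step 1
Reactants: 1 (R)-cyclohex-2-en-1-ol
Product: 2 (R)-(cyclohex-2-en-1-yloxy)triisopropylsilane
Conditions: i-Pr3SiOTf, 2,6-lutidine, CH2Cl2, 0 °C
Reagents that add atoms: triisopropylsilyl triflate, CC(C)[Si](OS(=O)(=O)C(F)(F)F)(C(C)C)C(C)C
Why: Standard O-silylation of a secondary allylic alcohol leaves the carbinol center untouched and gives a bulky, weakly nucleophilic ether oxygen that shields one alkene face and resists acylation by the ketene in step 2.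

Step 2
Reactants: 2 (R)-(cyclohex-2-en-1-yloxy)triisopropylsilane; 3 trichloroacetyl chloride
Product: 5 (1R,5R,6R)-8,8-dichloro-5-(triisopropylsilyloxy)bicyclo[4.2.0]octan-7-one, via dichloroketene 4 (not isolated)
Conditions: Zn–Cu couple, POCl3, Et2O, 23 °C, slow addition of 3
Reagents that add atoms: none
Why: Ketene–alkene [2+2] cycloaddition in which the ketene carbonyl carbon should bond to the alkene carbon next to the carbinol (future C7), so that the developing positive charge sits on the remote carbon (future C6) away from the inductively withdrawing C–O bond, while approach anti to the silyloxy group sets the cis ring fusion C6/C7 in the required absolute sense.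

Step 3
Reactants: 5 (1R,5R,6R)-8,8-dichloro-5-(triisopropylsilyloxy)bicyclo[4.2.0]octan-7-one
Product: 6 (1S,5R,6R)-5-(triisopropylsilyloxy)bicyclo[4.2.0]octan-7-one
Conditions: Zn, AcOH, 23 → 50 °C
Reagents that add atoms: none
Why: Zinc-mediated reductive dechlorination of an α,α-dichlorocyclobutanone is standard and leaves the three stereocenters untouched (the descriptor at C1 changes by priority only).

Step 4
Reactants: 6 (1S,5R,6R)-5-(triisopropylsilyloxy)bicyclo[4.2.0]octan-7-one; 7 propanal
Product: 9 8-(1-hydroxypropyl) ketone (aldol adduct; diastereomer mixture), via lithium enolate 8 (not isolated)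
Conditions: LDA, THF, −78 °C; then 7, −78 °C; aq. NH4Cl
Reagents that add atoms: none
Why: Kinetic deprotonation should occur at the unhindered cyclobutanone CH2 (future C8') and not at the ring-fusion CH, and the directed aldol addition to propanal gives a β-hydroxy ketone whose two new stereocenters are erased in step 5.

Step 5
Reactants: 9 8-(1-hydroxypropyl) ketone (aldol adduct)
Product: 11 (1R,5R,6R,E)-8-propylidene-5-(triisopropylsilyloxy)bicyclo[4.2.0]octan-7-one, via aldol mesylate 10 (not isolated)
Conditions: MsCl, Et3N, CH2Cl2, 0 °C; then DBU, 23 °C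
Reagents that add atoms: none
Why: Mesylation and E1cB elimination complete the aldol condensation to the conjugated exocyclic enone, and either alkene geometry serves step 6.

Step 6
Reactants: 11 (1R,5R,6R,E)-8-propylidene-5-(triisopropylsilyloxy)bicyclo[4.2.0]octan-7-one
Product: 12 (1S,5R,6R,8R)-8-propyl-5-(triisopropylsilyloxy)bicyclo[4.2.0]octan-7-one
Conditions: H2 (1 atm), 10% Pd/C, EtOAc, 23 °C
Reagents that add atoms: none
Why: Heterogeneous hydrogenation of the enone C=C should take place from the convex face of the cis-bicyclo[4.2.0]octane (the face of the ring-fusion hydrogens), which sets C8' with the propyl group on the concave face, cis to ring B.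

Step 7
Reactants: 12 (1S,5R,6R,8R)-8-propyl-5-(triisopropylsilyloxy)bicyclo[4.2.0]octan-7-one; 13 methyl 2-iodobenzoate
Product: 16 spiro-phthalide triisopropylsilyl ether, via arylmagnesium chloride 14 (not isolated), via magnesium alkoxide 15 (not isolated)
Conditions: 13, i-PrMgCl·LiCl, THF, −40 °C; then 12, −40 → 23 °C; aq. NH4Cl
Reagents that add atoms: none
Why: Grignard addition–lactonization: the ester-tolerant iodine–magnesium exchange gives an aryl Grignard that should add to the strained ketone from the convex face, anti to the concave propyl group (setting the spiro center C3' with oxygen cis to propyl), and the tertiary alkoxide then closes ring D on the ortho ester.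

Step 8
Reactants: 16 spiro-phthalide triisopropylsilyl ether
Product: 17 spiro-phthalide secondary alcohol (C7a–OH)
Conditions: Bu4NF, THF, 23 °C
Reagents that add atoms: none
Why: Fluoride cleavage of a silyl ether is standard, and the phthalide has no enolizable position that the basic fluoride could disturb.

Step 9
Reactants: 17 spiro-phthalide secondary alcohol
Product: 18 spiro-phthalide ketone (C7a=O)
Conditions: Dess–Martin periodinane, NaHCO3, CH2Cl2, 23 °C
Reagents that add atoms: none
Why: Buffered Dess–Martin oxidation is neutral, which avoids β-elimination of the lactone carboxylate from the new β-acyloxy ketone, and it removes the carbinol center once this has done its work as control element.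

Step 10
Reactants: 18 spiro-phthalide ketone
Product: 20 α-bromo ketone (Br on C3a; epimer mixture), via trimethylsilyl enol ether 19 (not isolated)
Conditions: Me3SiCl, LiN(SiMe3)2, THF, −78 °C; then N-bromosuccinimide, −78 → 0 °C
Reagents that add atoms: N-bromosuccinimide, O=C1CCC(=O)N1Br
Why: Kinetic enol silylation with in situ trapping should go to the CH2 side (C3a) and not to the hindered ring-fusion CH, and electrophilic bromination of the silyl enol ether fixes the halogen on C3a.

Step 11
Reactants: 20 α-bromo ketone
Product: 21 2-bromo triethylsilyl enol ether (OSiEt3 on C7a; Br on C3a)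
Conditions: Et3SiOTf, Et3N, CH2Cl2, −78 → 0 °C
Reagents that add atoms: triethylsilyl triflate, CC[Si](CC)(CC)OS(=O)(=O)C(F)(F)F
Why: Soft enolization removes the more acidic proton on the bromine-bearing carbon, so O-silylation should give the tetrasubstituted C7a=C3a enol ether without forming a free enolate toward C7.

Step 12
Reactants: 21 2-bromo triethylsilyl enol ether
Product: 24 2-(triethylsilyl)cyclohexenyl triflate of the spiro-phthalide bicycle (OTf on C7a; SiEt3 on C3a), via vinyllithium 22 (not isolated), via α-silyl lithium enolate 23 (not isolated)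
Conditions: t-BuLi (2.1 equiv), THF/Et2O/pentane, −110 → −60 °C; then N-(5-chloropyridin-2-yl)triflimide, −78 → 0 °C
Reagents that add atoms: N-(5-chloropyridin-2-yl)bis(trifluoromethanesulfonimide), O=S(=O)(N(c1ccc(Cl)cn1)S(=O)(=O)C(F)(F)F)C(F)(F)F
Why: Bromine–lithium exchange followed by 1,3 O→C silyl migration (retro-Brook rearrangement, the same sequence that converts 2-bromoaryl silyl ethers into 2-silylaryl triflates) should deliver the enolate of the α-silyl ketone regiospecifically, and O-triflation then gives the cyclohexyne precursor without an equilibrating base.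

Step 13
Reactants: 24 2-(triethylsilyl)cyclohexenyl triflate of the spiro-phthalide bicycle; 25 5-ethoxy-4-methyloxazole
Product: 28 ring-A 2-ethoxyfuran on the spiro-phthalide bicycle, via cyclohexyne 26 (not isolated), via bridged cycloadduct 27 (not isolated)
Conditions: CsF (5 equiv), 25 (10 equiv), MeCN, 23 °C, slow addition of 24
Reagents that add atoms: none
Why: Proposed new method: fluoride attacks the silicon on C3a of 24 and the resulting vinyl anion expels the C7a triflate to give the strained cyclohexyne 26, whose bent in-plane π bond should act as a strong dienophile toward the electron-rich 2-azadiene of oxazole 25 (termini C2 and C5), after which the 7-oxa-2-azabicyclo[2.2.1]heptadiene 27 loses acetonitrile by retro-[4+2] to give the aromatic furan 28. The closest known reaction types are the aryne–oxazole Diels–Alder/retro-Diels–Alder route to isobenzofurans, the alkyne–oxazole route to furans, and fluoride-induced generation and [4+2] trapping of cyclohexynes from silyl triflates. Ring A closes by intermolecular [4+2] cycloaddition, which forms C7a–C1 and C3a–C3 in one event, followed by cycloreversion; no stereocenter is created, and the neutral conditions at room temperature should leave the four existing ones and ring D alone. The step needs regioselectivity: the donor-free C2 terminus of 25, which carries the larger HOMO coefficient, must bond to C3a. The substrate should secure this because the cyclobutyl carbon C7 with its β-acyloxy group is inductively withdrawing, which makes C3a the more linear, more electrophilic and less hindered alkyne carbon (distortion model for 3-substituted cyclohexynes). A large excess of 25 and slow generation of 26 should keep the product furan from competing as a diene.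

Step 14
Reactants: 28 ring-A 2-ethoxyfuran; 29 butanal
Product: 31 3-(1-hydroxybutyl) butenolide (diastereomer mixture at C3 and C8), via oxocarbenium aldolate 30 (not isolated)
Conditions: BF3·OEt2, CH2Cl2, −78 °C; then aq. NaHCO3
Reagents that add atoms: water, O
Why: Vinylogous Mukaiyama-type aldol addition in which the free α-position (C3) of the 2-alkoxyfuran attacks the BF3-activated aldehyde and hydrolysis of the ethoxy-oxocarbenium on work-up releases the butenolide, whose two new stereocenters disappear in step 15.

Step 15
Reactants: 31 3-(1-hydroxybutyl) butenolide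
Product: 33 target CNP0248594.2, via mesylate 32 (not isolated)
Conditions: MsCl, Et3N, CH2Cl2, 0 °C; then DBU, 23 °C
Reagents that add atoms: none
Why: Mesylation and E1cB elimination through the acidic C3–H should give the exocyclic enol-lactone alkene with Z geometry, because the propyl chain then avoids the C4 methylene of ring B (the usual outcome for 3-alkylidenephthalides).

Compound list

1 | (R)-cyclohex-2-en-1-ol | O[C@H]1C=CCCC1 | starting material
2 | (R)-(cyclohex-2-en-1-yloxy)triisopropylsilane | CC(C)[Si](O[C@H]1C=CCCC1)(C(C)C)C(C)C | intermediate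
3 | trichloroacetyl chloride | ClC(Cl)(Cl)C(Cl)=O | starting material
4 | dichloroketene | ClC(Cl)=C=O | intermediate (not isolated)
5 | (1R,5R,6R)-8,8-dichloro-5-(triisopropylsilyloxy)bicyclo[4.2.0]octan-7-one; cis-fused, silyloxy anti to the four-membered ring | CC(C)[Si](O[C@@H]1CCC[C@H]2C(Cl)(Cl)C(=O)[C@@H]12)(C(C)C)C(C)C | intermediate
6 | (1S,5R,6R)-5-(triisopropylsilyloxy)bicyclo[4.2.0]octan-7-one | CC(C)[Si](O[C@@H]1CCC[C@H]2CC(=O)[C@@H]12)(C(C)C)C(C)C | intermediate
7 | propanal | CCC=O | starting material
8 | lithium enolate of 6 (O–Li on C7, C7=C8) | CC(C)[Si](O[C@@H]1CCC[C@H]2C=C(O[Li])[C@@H]12)(C(C)C)C(C)C | intermediate (not isolated)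
9 | 8-(1-hydroxypropyl) derivative of 6 (aldol adduct; mixture at C8 and the carbinol) | CC(C)[Si](O[C@@H]1CCC[C@H]2C(C(O)CC)C(=O)[C@@H]12)(C(C)C)C(C)C | intermediate
10 | methanesulfonate of 9 | CC(C)[Si](O[C@@H]1CCC[C@H]2C(C(CC)OS(C)(=O)=O)C(=O)[C@@H]12)(C(C)C)C(C)C | intermediate (not isolated)
11 | (1R,5R,6R,E)-8-propylidene-5-(triisopropylsilyloxy)bicyclo[4.2.0]octan-7-one | CC(C)[Si](O[C@@H]1CCC[C@H]2/C(=C\CC)C(=O)[C@@H]12)(C(C)C)C(C)C | intermediate
12 | (1S,5R,6R,8R)-8-propyl-5-(triisopropylsilyloxy)bicyclo[4.2.0]octan-7-one; propyl cis to the six-membered ring | CC(C)[Si](O[C@@H]1CCC[C@H]2[C@@H](CCC)C(=O)[C@@H]12)(C(C)C)C(C)C | intermediate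
13 | methyl 2-iodobenzoate | COC(=O)c1ccccc1I | starting material
14 | [2-(methoxycarbonyl)phenyl]magnesium chloride (LiCl complex) | COC(=O)c1ccccc1[Mg]Cl | intermediate (not isolated)
15 | chloromagnesium alkoxide from addition of 14 to 12 (aryl on the convex face) | CC(C)[Si](O[C@@H]1CCC[C@H]2[C@@H](CCC)[C@@](c3ccccc3C(=O)OC)(O[Mg]Cl)[C@@H]12)(C(C)C)C(C)C | intermediate (not isolated)
16 | spiro-phthalide triisopropylsilyl ether: ring B (C7a–OSi, R) cis-fused at C6/C7 to ring C; C8' propyl cis to C5; C3' spiro to ring D with lactone oxygen cis to propyl; C6, C7, C3', C8' arranged as in 33 | CC(C)[Si](O[C@@H]1CCC[C@H]2[C@@H](CCC)[C@@]3(OC(=O)c4ccccc43)[C@@H]12)(C(C)C)C(C)C | intermediate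
17 | spiro-phthalide alcohol (C7a–OH, R; other centers as in 16) | O[C@@H]1CCC[C@H]2[C@@H](CCC)[C@@]3(OC(=O)c4ccccc43)[C@@H]12 | intermediate
18 | spiro-phthalide ketone (C7a=O; C6, C7, C3', C8' as in 33) | O=C1CCC[C@H]2[C@@H](CCC)[C@@]3(OC(=O)c4ccccc43)[C@@H]12 | intermediate
19 | trimethylsilyl enol ether of 18 (C7a=C3a) | C[Si](C)(C)OC1=CCC[C@H]2[C@@H](CCC)[C@@]3(OC(=O)c4ccccc43)[C@@H]12 | intermediate (not isolated)
20 | α-bromo ketone (Br on C3a, both epimers) | O=C1C(Br)CC[C@H]2[C@@H](CCC)[C@@]3(OC(=O)c4ccccc43)[C@@H]12 | intermediate
21 | 2-bromo triethylsilyl enol ether (OSiEt3 on C7a, Br on C3a) | CC[Si](CC)(CC)OC1=C(Br)CC[C@H]2[C@@H](CCC)[C@@]3(OC(=O)c4ccccc43)[C@@H]12 | intermediate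
22 | vinyllithium (Li on C3a, OSiEt3 on C7a) | CC[Si](CC)(CC)OC1=C([Li])CC[C@H]2[C@@H](CCC)[C@@]3(OC(=O)c4ccccc43)[C@@H]12 | intermediate (not isolated)
23 | lithium enolate of the α-silyl ketone (O–Li on C7a, SiEt3 on C3a) | [Li]OC1=C([Si](CC)(CC)CC)CC[C@H]2[C@@H](CCC)[C@@]3(OC(=O)c4ccccc43)[C@@H]12 | intermediate (not isolated)
24 | 2-(triethylsilyl)cyclohexenyl triflate of the spiro-phthalide bicycle (OTf on C7a, SiEt3 on C3a) | FC(F)(F)S(=O)(=O)OC1=C([Si](CC)(CC)CC)CC[C@H]2[C@@H](CCC)[C@@]3(OC(=O)c4ccccc43)[C@@H]12 | intermediate (key-step precursor)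
25 | 5-ethoxy-4-methyloxazole | CCOc1ocnc1C | starting material
26 | cyclohexyne (C3a≡C7a) of the spiro-phthalide bicycle | C1#CCC[C@H]2[C@@H](CCC)[C@@]3(OC(=O)c4ccccc43)[C@@H]12 | intermediate (not isolated)
27 | 7-oxa-2-azabicyclo[2.2.1]heptadiene cycloadduct (oxazole C2 on C3a, C5 on C7a; either bridge diastereomer) | CCOC15OC(N=C5C)C(CC[C@H]2[C@@H](CCC)[C@@]3(OC(=O)c4ccccc43)[C@H]26)=C16 | intermediate (not isolated)
28 | ring-A 2-ethoxyfuran on the spiro-phthalide bicycle (OEt carbon on C7a, CH on C3a) | CCOc1occ2CC[C@H]3[C@@H](CCC)[C@@]4(OC(=O)c5ccccc54)[C@H]3c12 | intermediate (key-step product)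
29 | butanal | CCCC=O | starting material
30 | ethoxy-oxocarbenium trifluoroborate aldolate (zwitterion) | CCCC(O[B-](F)(F)F)C1OC(=[O+]CC)C2=C1CC[C@H]1[C@@H](CCC)[C@@]3(OC(=O)c4ccccc43)[C@@H]21 | intermediate (not isolated)
31 | 3-(1-hydroxybutyl) butenolide (mixture at C3 and C8) | CCCC(O)C1OC(=O)C2=C1CC[C@H]1[C@@H](CCC)[C@@]3(OC(=O)c4ccccc43)[C@@H]21 | intermediate
32 | methanesulfonate of 31 | CCCC(OS(C)(=O)=O)C1OC(=O)C2=C1CC[C@H]1[C@@H](CCC)[C@@]3(OC(=O)c4ccccc43)[C@@H]21 | intermediate (not isolated)
33 | CNP0248594.2: (Z)-3-butylidene butenolide fused to ring B, (6S,7R,3'R,8'R) | CCC/C=C1\OC(=O)C2=C1CC[C@H]1[C@@H](CCC)[C@@]3(OC(=O)c4ccccc43)[C@@H]21 | target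

Total steps: 15. Longest linear sequence: 15 steps (1 → 33).

Steps most likely to fail

1. Step 13 (Proposed new method). The oxazole may bond in the reverse orientation, its nitrogen may attack the cyclohexyne, or the furan formed may trap further cyclohexyne, so that ring A closes with the wrong regiochemistry or not at all. The fallback uses known chemistry without a cyclohexyne and sets out from ketone 18. Vilsmeier-type bromoformylation (PBr3, DMF, CHCl3) should give the 2-bromo enal F1, with bromine on C7a and the formyl group on C3a, the only α-carbon that can become sp2. Luche reduction (NaBH4, CeCl3·7H2O, MeOH) gives the bromo allylic alcohol F2. Carbonylative lactonization (CO, Pd(PPh3)4, K2CO3, DMF) closes ring A as the butenolide F3 with C1 on C7a. t-BuMe2SiOTf and Et3N give the 2-silyloxyfuran F4, and its BF3·OEt2-promoted vinylogous Mukaiyama aldol addition to butanal 29 comes back to the route at 31.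

2. Step 12. Addition of tert-butyllithium or of vinyllithium 22 to the phthalide carbonyl may compete with the halogen–lithium exchange and the silyl migration. The fallback avoids alkyllithium reagents and sets out from ketone 18. Condensation with 1,1-dimethylhydrazine gives the N,N-dimethylhydrazone F5. LDA and then Et3SiCl silylate its CH2 carbon (C3a) to give the α-triethylsilyl hydrazone F6. Buffered aqueous CuCl2 hydrolysis gives the α-triethylsilyl ketone F7. KN(SiMe3)2 and N-(5-chloropyridin-2-yl)triflimide at −78 °C then convert F7 into 24 by deprotonation at the silicon-bearing carbon, the more acidic site. This last step is the weak point of the fallback, because the ring-fusion proton must stay untouched.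

3. Step 2. The allylic silyloxy group slows the cycloaddition, so ketene oligomerization and zinc-salt-induced loss of the silyl ether may compete and conversion may stay low. The fallback uses a more electrophilic two-carbon partner without zinc and sets out from silyl ether 2. N,N-Dimethylacetamide, Tf2O and 2,4,6-collidine in ClCH2CH2Cl give the N,N-dimethylketeniminium triflate F8. Its [2+2] cycloaddition to 2, with the same regiochemical and facial preference, gives the cyclobutaniminium triflate F9, and aqueous NaHCO3 hydrolysis comes back to the route at 6, which also makes step 3 unnecessary.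

Further compounds

F1 | step 13 | 2-bromo enal (Br on C7a, CHO on C3a; other centers as in 18) | BrC1=C(C=O)CC[C@H]2[C@@H](CCC)[C@@]3(OC(=O)c4ccccc43)[C@@H]12
F2 | step 13 | bromo allylic alcohol (Br on C7a, CH2OH on C3a) | BrC1=C(CO)CC[C@H]2[C@@H](CCC)[C@@]3(OC(=O)c4ccccc43)[C@@H]12
F3 | step 13 | ring-A butenolide with C3 as CH2 | C1OC(=O)C2=C1CC[C@H]1[C@@H](CCC)[C@@]3(OC(=O)c4ccccc43)[C@@H]21
F4 | step 13 | ring-A 2-(tert-butyldimethylsilyloxy)furan | CC(C)(C)[Si](C)(C)Oc1occ2CC[C@H]3[C@@H](CCC)[C@@]4(OC(=O)c5ccccc54)[C@H]3c12
F5 | step 12 | N,N-dimethylhydrazone of 18 | CN(C)N=C1CCC[C@H]2[C@@H](CCC)[C@@]3(OC(=O)c4ccccc43)[C@@H]12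
F6 | step 12 | α-triethylsilyl hydrazone (Si on C3a) | CN(C)N=C1C([Si](CC)(CC)CC)CC[C@H]2[C@@H](CCC)[C@@]3(OC(=O)c4ccccc43)[C@@H]12
F7 | step 12 | α-triethylsilyl ketone (Si on C3a) | O=C1C([Si](CC)(CC)CC)CC[C@H]2[C@@H](CCC)[C@@]3(OC(=O)c4ccccc43)[C@@H]12
F8 | step 2 | N,N-dimethylketeniminium triflate | C=C=[N+](C)C.[O-]S(=O)(=O)C(F)(F)F
F9 | step 2 | cyclobutaniminium triflate corresponding to 6 | CC(C)[Si](O[C@@H]1CCC[C@H]2CC(=[N+](C)C)[C@@H]12)(C(C)C)C(C)C.[O-]S(=O)(=O)C(F)(F)F
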